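The runs were generated by integration on assumed constants.

**Two clocks.** In the elm run substrate levels off with a half-life of about 0.790 h, far shorter than the 36.2 h on which material turns into target. I count in the second clock, the pool half-life: the time in which the material charged that has not yet passed through target halves. I read it from the elm target readings at 3.00 h and 6.00 h, each with a scatter of 1 percentage point, so it is a rough reading.

| setting | elm | maple | north-east | north-west | south-west | east | north |
|---|---|---|---|---|---|---|---|
| substrate | 0.080 M | 0.12 M | 0.12 M | 0.12 M | 0.12 M | 0.12 M | 0.12 M |
| reagent | 0.10 M | 0.10 M | 0.100 M | 0.200 M | 0.400 M | 0.800 M | 1.50 M |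
| catalyst | 0.24 mM | 0.48 mM | 0.24 mM | 0.24 mM | 0.24 mM | 0.24 mM | 0.24 mM |
| remark | run made earlier | run made earlier |  |  |  |  |  |
| time |  |  | 25 h | 25 h | 25 h | 25 h | 25 h |

- elm (time / h: target / %, substrate / %): 1.33: 0.7, 45.1; 3.00: 3.3, 26.7; 6.00: 8.7, 22.0; 15.0: 18.8, 20.3
- maple (time / h: target / %, substrate / %): 4.00: 10.5, 22.3; 8.00: 20.4, 21.3; 12.0: 25.0, 19.6; 15.0: 27.4, 16.7

(scatter of a reading: 1 percentage point)

- amount of target at the end, in percent of the substrate charged for north-east, north-west, south-west, east, north, in this order
- the course of these numbers from the first flask to the last (falls all the way / rises all the way / rises, then falls / falls, then rises / hardly changes)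

- the numbers in the tables scatter with a standard deviation of 1 percentage point
- "hardly changes" means that all values lie within two and a half points (for a concentration: within two and a half percent of the largest)

**Fast rung.** At 3.00 h the elm run shows substrate at 26.7% and target at 3.3%, so 70.0% sits in an unseen form. On this rung the flask is a pool waiting to drain.

**Slow rung.** The north-east flask has the catalyst and reagent of the elm run but more substrate. I take the half-life to carry over, so by my count its 25 h is 0.691 pool half-lives. My reckoning leaves 61.9% of the charge in the pool and has 38.1% converted in north-east.

**Slowest rung.** I expect part of that to leave target again. In the maple run the hourly gain of target falls by a factor of 3.09 between the early and the late intervals, while 75.0% of the charge is still not target at 12.0 h. I take this as target being used up, and I assume that reagent acts both in the making and in this loss, though both runs used one reagent level. On that assumption the count grows with reagent, to 10.4 pool half-lives in north, and the loss grows with it. So I commit to a row that rises, then falls.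

**The forecast.** The forecast puts the row flat at 16%, calls its course "hardly changes", and says of its assumption: “if the catalyst is saturated and turnover-limited, the row stays flat”. There we part.

**The flask.** Target ends at 21.2%, 25.8%, 19.1%, 4.97% and 0.317%: rises, then falls, turning near 0.20 M.

    reagent + catalyst + intermediate → catalyst + target (k = 0.330 /M²/s)
    substrate + catalyst ⇌ catalyst + intermediate (K = 3.00, k = 0.860 /M/s)
    target ⇌ isomer of the product (K = 0.400, k = 1.80 × 10⁻⁶ /s)
    reagent + target → over-reaction product (k = 1.00 × 10⁻⁴ /M/s)

**The loss.** In north-east the count leaves 61.9%, and substrate plus intermediate stand at 68.6%. In north, 10.4 pool half-lives leave 0.0760%. The pool there has drained to 0.259% of substrate plus intermediate, yet target is scarce at 0.317%, and the main reason is the conversion of reagent and target into over-reaction product: with that step taken away, north ends with 89.3% of target.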